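**Retrosynthetic overview**

1. Numbering: oxane O1, C2 (Me, OH), C3 (Br), C4, C5, C6; side chain C7 (Cl, Me), C8=C9 (Br). The hemiketal is the closed form of a 6-hydroxy-3-bromo-2-ketone, so O1–C2 closes last, after bromide displaces a C3 tosylate with inversion.
2. C8=C9 comes from a Takai olefination of a lactol; C7–Cl comes from chlorination of a γ-lactone enolate (C8 carbonyl, O1–C6 alkoxy) anti to the C5 side chain.
3. Key disconnection C5–C6. Enabling feature: C6 is an isolated O-bound methylene (O1–C6H2–C5), i.e. a hydroxymethyl group on C5, and C5 lies 1,3 to the heteroatom-bearing C3 and β to C8. A C3–O–SiMe2–CH2 radical can therefore close a temporary 1,2-oxasilinane ring 6-exo onto C5 of a C5=C7–C8 enoate.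
4. Stereochemistry: C3 is set by reagent-controlled allylboration and relayed C3 → C5 (key step) → C7 (enolate chlorination) → C3 again (inversion to the bromide); C2 settles thermodynamically.
5. Ring order: 1,2-oxasilinane (temporary, key step) → γ-butyrolactone (temporary, same step) → oxane hemiketal (last step).

Key step: step 5

Assumption: the allylboration of 2 is taken to follow the usual facial sense of this reagent class for aldehydes whose substituent outranks allyl, so the reagent of the (−)-α-pinene series is chosen for the (3R)-alcohol.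

**Step 1**
Reactants: 1 methyl 2,2-dimethoxypropanoate
Product: 2 2,2-dimethoxypropanal
Conditions: i-Bu2AlH (1.05 equiv), CH2Cl2, −78 °C; aqueous Rochelle salt work-up; used as a crude solution
Reagents that add atoms: none
Why: Ester-to-aldehyde reduction with i-Bu2AlH at −78 °C should stop at the aluminium hemiacetal, which is stabilised by chelation to the α-methoxy groups and releases the aldehyde only on work-up; no stereocenter is formed.

**Step 2**
Reactants: 2 2,2-dimethoxypropanal; 3 B-allyldiisopinocampheylborane of the (−)-α-pinene series, (+)-Ipc2B(allyl)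
Product: 5 (3R)-2,2-dimethoxyhex-5-en-3-ol, via borinate 4 (not isolated)
Conditions: Et2O, −78 °C; then NaOH (3 M aq.), 30% H2O2, 0 °C to rt
Reagents that add atoms: B-allyldiisopinocampheylborane 3, C=CCB([C@H]1C[C@H]2C[C@@H]([C@@H]1C)C2(C)C)[C@H]1C[C@H]2C[C@@H]([C@@H]1C)C2(C)C
Why: Brown asymmetric allylboration delivers the allyl group through a closed chair transition state under control of the isopinocampheyl groups, which should set C3 as (R).

**Step 3**
Reactants: 5 (3R)-2,2-dimethoxyhex-5-en-3-ol; 6 methyl methacrylate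
Product: 7 methyl (2E,5R)-5-hydroxy-6,6-dimethoxy-2-methylhept-2-enoate
Conditions: second-generation Hoveyda–Grubbs catalyst (5 mol %), methyl methacrylate (10 equiv), CH2Cl2, 40 °C
Reagents that add atoms: methyl methacrylate 6, C=C(C)C(=O)OC
Why: Olefin cross-metathesis of a terminal alkene with the electron-poor 1,1-disubstituted methacrylate is selective for the cross product and should give the (E)-trisubstituted enoate, leaving the carbinol centre untouched.

**Step 4**
Reactants: 7 methyl (2E,5R)-5-hydroxy-6,6-dimethoxy-2-methylhept-2-enoate; 8 (bromomethyl)chlorodimethylsilane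
Product: 9 methyl (2E,5R)-5-{[(bromomethyl)dimethylsilyl]oxy}-6,6-dimethoxy-2-methylhept-2-enoate
Conditions: Et3N, DMAP (cat.), CH2Cl2, 0 °C
Reagents that add atoms: (bromomethyl)chlorodimethylsilane 8, C[Si](C)(Cl)CBr
Why: O-Silylation of the secondary alcohol with the chlorosilane under amine base installs the radical precursor on the C3 oxygen with retention at C3.

**Step 5**
Reactants: 9 methyl (2E,5R)-5-{[(bromomethyl)dimethylsilyl]oxy}-6,6-dimethoxy-2-methylhept-2-enoate
Product: 12 (4S)-4-[(2R)-2-hydroxy-3,3-dimethoxybutyl]-3-methyloxolan-2-one (both C3 epimers), via oxasilinane 10 (not isolated), via diol ester 11 (not isolated)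
Conditions: Bu3SnH (1.3 equiv, syringe pump), AIBN (0.1 equiv), PhH (0.01 M), 80 °C; then KF, KHCO3, 30% H2O2, THF–MeOH, 40 °C; then DBU (0.1 equiv), PhMe, 60 °C
Reagents that add atoms: hydrogen peroxide, OO
Why: Bromine abstraction by the stannyl radical gives the α-silylmethyl radical, which adds to C5, the β-carbon of the enoate, and the α-ester radical is reduced by Bu3SnH (Nishiyama–Stork silicon-tethered radical cyclization); Tamao–Fleming oxidation of the C–Si bond then turns C6 into the hydroxymethyl group whose oxygen is the future ring oxygen O1. The temporary 1,2-oxasilinane ring closes in the 6-exo-trig mode, and the γ-lactone closes afterwards by 5-exo-trig acyl substitution of the C6 hydroxyl on the methyl ester. The new C5 stereocenter is controlled by the C3 carbinol centre through a chair-like transition state in which the 1,1-dimethoxyethyl group at C3 and the enoate arm at C5 are both equatorial (cis on the silacycle). The step needs 6-exo over 7-endo closure and one face of C5: the polarised enoate with its fully substituted α-carbon should secure the first and the bulky equatorial ketal substituent the second. C7 forms as a mixture of epimers, which is harmless because it is planarised and set in step 7.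

**Step 6**
Reactants: 12 (4S)-4-[(2R)-2-hydroxy-3,3-dimethoxybutyl]-3-methyloxolan-2-one
Product: 13 (2R)-3,3-dimethoxy-1-[(3S)-4-methyl-5-oxooxolan-3-yl]butan-2-yl 4-methylbenzenesulfonate (both epimers at the methyl-bearing carbon)
Conditions: TsCl, pyridine, DMAP (cat.), CH2Cl2, 0 °C to rt
Reagents that add atoms: 4-methylbenzenesulfonyl chloride, Cc1ccc(cc1)S(Cl)(=O)=O
Why: DMAP-catalysed sulfonylation of the only free hydroxyl protects O3 through the next steps and makes it the leaving group for the late bromide displacement, with retention at C3.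

**Step 7**
Reactants: 13 (2R)-3,3-dimethoxy-1-[(3S)-4-methyl-5-oxooxolan-3-yl]butan-2-yl 4-methylbenzenesulfonate
Product: 15 (2R)-1-[(3R,4S)-4-chloro-4-methyl-5-oxooxolan-3-yl]-3,3-dimethoxybutan-2-yl 4-methylbenzenesulfonate, via lithium enolate 14 (not isolated)
Conditions: LiN(SiMe3)2 (1.05 equiv), THF, −78 °C; then N-chlorosuccinimide, −78 °C
Reagents that add atoms: N-chlorosuccinimide, O=C1CCC(=O)N1Cl
Why: Both C7 epimers converge on one lactone enolate, which NCS should chlorinate on the face anti to the C5 side chain (electrophilic α-chlorination of a β-substituted γ-butyrolactone enolate), setting C7 with chlorine trans to that chain.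

**Step 8**
Reactants: 15 (2R)-1-[(3R,4S)-4-chloro-4-methyl-5-oxooxolan-3-yl]-3,3-dimethoxybutan-2-yl 4-methylbenzenesulfonate
Product: 16 (2R)-1-[(3R,4S)-4-chloro-5-hydroxy-4-methyloxolan-3-yl]-3,3-dimethoxybutan-2-yl 4-methylbenzenesulfonate (both anomers)
Conditions: i-Bu2AlH (1.1 equiv), CH2Cl2, −78 °C; aqueous Rochelle salt work-up
Reagents that add atoms: none
Why: Reduction of a γ-lactone with i-Bu2AlH at −78 °C should stop at the lactol because the aluminium hemiacetal survives until work-up; only the anomeric centre, a mixture that is lost in the next step, is created.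

**Step 9**
Reactants: 16 (2R)-1-[(3R,4S)-4-chloro-5-hydroxy-4-methyloxolan-3-yl]-3,3-dimethoxybutan-2-yl 4-methylbenzenesulfonate; 17 bromoform
Product: 18 (3R,5R,6S,7E)-8-bromo-6-chloro-5-(hydroxymethyl)-2,2-dimethoxy-6-methyloct-7-en-3-yl 4-methylbenzenesulfonate
Conditions: CrCl2 (8 equiv), CHBr3 (3 equiv), THF, 0 °C to rt
Reagents that add atoms: bromoform 17, BrC(Br)Br
Why: In the Takai olefination the lactol opens to the α-chloro aldehyde, which has no α-hydrogen, and the gem-dichromium reagent from CHBr3 and CrCl2 should give the (E)-bromoalkene by addition and anti elimination, freeing the C6 hydroxyl.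

**Step 10**
Reactants: 18 (3R,5R,6S,7E)-8-bromo-6-chloro-5-(hydroxymethyl)-2,2-dimethoxy-6-methyloct-7-en-3-yl 4-methylbenzenesulfonate
Product: 20 (2R,3S,5R)-3-bromo-5-[(2S,3E)-4-bromo-2-chlorobut-3-en-2-yl]-2-methyloxan-2-ol, via tosyloxy ketone 19 (not isolated)
Conditions: HCl (1 M aq.), THF, 0 °C to rt; then LiBr (5 equiv), acetone, rt
Reagents that add atoms: water, O; lithium bromide, [Li+].[Br-]
Why: Acid hydrolysis of the dimethyl ketal gives the α-tosyloxy ketone, bromide displaces the sulfonate in an SN2 reaction that the adjacent carbonyl accelerates and that inverts C3, and the 6-hydroxy ketone closes to the hemiketal; C2 settles under thermodynamic control with the hydroxyl axial (anomeric effect) and methyl, bromine and side chain equatorial, the arrangement that bromide exchange at C3 also favours.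

**Compound list**

1 | methyl 2,2-dimethoxypropanoate | COC(=O)C(C)(OC)OC | starting material
2 | 2,2-dimethoxypropanal | CC(OC)(OC)C=O | intermediate
3 | B-allyldiisopinocampheylborane of the (−)-α-pinene series, (+)-Ipc2B(allyl) | C=CCB([C@H]1C[C@H]2C[C@@H]([C@@H]1C)C2(C)C)[C@H]1C[C@H]2C[C@@H]([C@@H]1C)C2(C)C | starting material
4 | (3R)-2,2-dimethoxyhex-5-en-3-yl diisopinocampheylborinate (isopinocampheyl groups of the (−)-α-pinene series) | CC(OC)(OC)[C@@H](CC=C)OB([C@H]1C[C@H]2C[C@@H]([C@@H]1C)C2(C)C)[C@H]1C[C@H]2C[C@@H]([C@@H]1C)C2(C)C | intermediate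
5 | (3R)-2,2-dimethoxyhex-5-en-3-ol | CC(OC)(OC)[C@H](O)CC=C | intermediate
6 | methyl methacrylate | C=C(C)C(=O)OC | starting material
7 | methyl (2E,5R)-5-hydroxy-6,6-dimethoxy-2-methylhept-2-enoate | CC(OC)(OC)[C@H](O)C/C=C(\C)C(=O)OC | intermediate
8 | (bromomethyl)chlorodimethylsilane | C[Si](C)(Cl)CBr | starting material
9 | methyl (2E,5R)-5-{[(bromomethyl)dimethylsilyl]oxy}-6,6-dimethoxy-2-methylhept-2-enoate | CC(OC)(OC)[C@H](O[Si](C)(C)CBr)C/C=C(\C)C(=O)OC | intermediate
10 | methyl 2-[(4S,6R)-6-(1,1-dimethoxyethyl)-2,2-dimethyl-1,2-oxasilinan-4-yl]propanoate (both epimers at the propanoate C2) | C[Si]1(C)C[C@H](C(C)C(=O)OC)C[C@H](C(C)(OC)OC)O1 | intermediate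
11 | methyl (3S,5R)-5-hydroxy-3-(hydroxymethyl)-6,6-dimethoxy-2-methylheptanoate (both C2 epimers) | COC(=O)C(C)[C@@H](CO)C[C@@H](O)C(C)(OC)OC | intermediate
12 | (4S)-4-[(2R)-2-hydroxy-3,3-dimethoxybutyl]-3-methyloxolan-2-one (both C3 epimers) | CC1C(=O)OC[C@H]1C[C@@H](O)C(C)(OC)OC | intermediate
13 | (2R)-3,3-dimethoxy-1-[(3S)-4-methyl-5-oxooxolan-3-yl]butan-2-yl 4-methylbenzenesulfonate (both epimers at the methyl-bearing carbon) | CC1C(=O)OC[C@H]1C[C@@H](OS(=O)(=O)c2ccc(C)cc2)C(C)(OC)OC | intermediate
14 | lithium (4S)-4-{(2R)-3,3-dimethoxy-2-[(4-methylbenzenesulfonyl)oxy]butyl}-3-methyl-4,5-dihydrofuran-2-olate | [Li+].CC1=C([O-])OC[C@H]1C[C@@H](OS(=O)(=O)c2ccc(C)cc2)C(C)(OC)OC | intermediate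
15 | (2R)-1-[(3R,4S)-4-chloro-4-methyl-5-oxooxolan-3-yl]-3,3-dimethoxybutan-2-yl 4-methylbenzenesulfonate | C[C@@]1(Cl)C(=O)OC[C@H]1C[C@@H](OS(=O)(=O)c2ccc(C)cc2)C(C)(OC)OC | intermediate
16 | (2R)-1-[(3R,4S)-4-chloro-5-hydroxy-4-methyloxolan-3-yl]-3,3-dimethoxybutan-2-yl 4-methylbenzenesulfonate (both anomers) | C[C@@]1(Cl)C(O)OC[C@H]1C[C@@H](OS(=O)(=O)c2ccc(C)cc2)C(C)(OC)OC | intermediate
17 | bromoform | BrC(Br)Br | starting material
18 | (3R,5R,6S,7E)-8-bromo-6-chloro-5-(hydroxymethyl)-2,2-dimethoxy-6-methyloct-7-en-3-yl 4-methylbenzenesulfonate | C[C@@](Cl)(/C=C/Br)[C@H](C[C@@H](OS(=O)(=O)c1ccc(C)cc1)C(C)(OC)OC)CO | intermediate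
19 | (3R,5R,6S,7E)-8-bromo-6-chloro-5-(hydroxymethyl)-6-methyl-2-oxooct-7-en-3-yl 4-methylbenzenesulfonate (open form, in equilibrium with its cyclic hemiketal) | C[C@@](Cl)(/C=C/Br)[C@H](C[C@@H](OS(=O)(=O)c1ccc(C)cc1)C(C)=O)CO | intermediate
20 | (2R,3S,5R)-3-bromo-5-[(2S,3E)-4-bromo-2-chlorobut-3-en-2-yl]-2-methyloxan-2-ol | C[C@@](Cl)(/C=C/Br)[C@H]1CO[C@@](C)(O)[C@@H](Br)C1 | target

**Totals**

Total step count: 10. Longest linear sequence: 10 steps, from 1 to 20.

**Steps most likely to fail**

Step 5 (key step). What may go wrong: reduction of the α-silylmethyl radical before it cyclises, competing 7-endo closure, or poor facial selectivity in the 6-exo closure, which would erode the diastereomeric purity. Fallback: the C5–C6 bond is made by conjugate addition to a ring template instead of by a tethered radical. Starting from 5, acylation with methacryloyl chloride (Et3N, DMAP) gives the ester (3R)-2,2-dimethoxyhex-5-en-3-yl 2-methylprop-2-enoate F1. Ring-closing metathesis (second-generation Grubbs catalyst) gives the unsaturated δ-lactone (6R)-6-(1,1-dimethoxyethyl)-3-methyl-5,6-dihydro-2H-pyran-2-one F2. Copper-mediated 1,4-addition of i-PrOMe2SiCH2MgCl (CuI, Me3SiCl), which should occur trans to the C6 substituent of the lactone, gives (4S,6R)-6-(1,1-dimethoxyethyl)-4-{[dimethyl(propan-2-yloxy)silyl]methyl}-3-methyloxan-2-one F3. Tamao–Fleming oxidation gives (4S,6R)-6-(1,1-dimethoxyethyl)-4-(hydroxymethyl)-3-methyloxan-2-one F4, and DBU-mediated translactonisation to the γ-lactone returns to the route at 12.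

Step 9. What may go wrong: slow opening of the hindered lactol, halide exchange on chromium that contaminates the bromoalkene with chloroalkene, and reduction of the α-chloro aldehyde by divalent chromium. Fallback: from 16, Seyferth–Gilbert homologation with the Ohira–Bestmann reagent (dimethyl (1-diazo-2-oxopropyl)phosphonate, K2CO3, MeOH) gives the alkyne (3R,5R,6S)-6-chloro-5-(hydroxymethyl)-2,2-dimethoxy-6-methyloct-7-yn-3-yl 4-methylbenzenesulfonate F5. Hydrozirconation with Cp2Zr(H)Cl followed by bromination with NBS should give the (E)-bromoalkene and returns to the route at 18.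

Step 10. What may go wrong: slow hydrolysis of the ketal, which is deactivated by the neighbouring sulfonate, solvolysis of the tertiary allylic chloride under the acid required, and intramolecular O-alkylation by the C6 hydroxyl in competition with bromide. Fallback: the C3 bromide is introduced by reductive bromination of an enone instead of by displacement. From 12, syn-dehydration with methyl N-(triethylammoniosulfonyl)carbamate (only C4 carries a β-hydrogen) gives the alkene (4S)-4-[(1E)-3,3-dimethoxybut-1-en-1-yl]-3-methyloxolan-2-one F6. Chlorination, i-Bu2AlH reduction and Takai olefination under the conditions of steps 7 to 9 give in turn the chloro lactone (3S,4R)-3-chloro-4-[(1E)-3,3-dimethoxybut-1-en-1-yl]-3-methyloxolan-2-one F7, the lactol (3S,4R)-3-chloro-4-[(1E)-3,3-dimethoxybut-1-en-1-yl]-3-methyloxolan-2-ol F8 and the bromodiene (2R,3S,4E)-5-bromo-3-chloro-2-[(1E)-3,3-dimethoxybut-1-en-1-yl]-3-methylpent-4-en-1-ol F9. Mild acid hydrolysis of the allylic ketal gives the enone (3E,5R,6S,7E)-8-bromo-6-chloro-5-(hydroxymethyl)-6-methylocta-3,7-dien-2-one F10. Conjugate reduction with [(Ph3P)CuH]6 and trapping of the copper enolate with NBS should brominate C3 regiospecifically, after which the product closes and equilibrates to 20.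

**Further compounds**

F1 | step 5 | (3R)-2,2-dimethoxyhex-5-en-3-yl 2-methylprop-2-enoate | CC(OC)(OC)[C@H](OC(=O)C(C)=C)CC=C
F2 | step 5 | (6R)-6-(1,1-dimethoxyethyl)-3-methyl-5,6-dihydro-2H-pyran-2-one | CC1=CC[C@H](C(C)(OC)OC)OC1=O
F3 | step 5 | (4S,6R)-6-(1,1-dimethoxyethyl)-4-{[dimethyl(propan-2-yloxy)silyl]methyl}-3-methyloxan-2-one (both C3 epimers) | CC1[C@@H](C[Si](C)(C)OC(C)C)C[C@H](C(C)(OC)OC)OC1=O
F4 | step 5 | (4S,6R)-6-(1,1-dimethoxyethyl)-4-(hydroxymethyl)-3-methyloxan-2-one (both C3 epimers) | CC1[C@@H](CO)C[C@H](C(C)(OC)OC)OC1=O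
F5 | step 9 | (3R,5R,6S)-6-chloro-5-(hydroxymethyl)-2,2-dimethoxy-6-methyloct-7-yn-3-yl 4-methylbenzenesulfonate | C[C@@](Cl)(C#C)[C@H](C[C@@H](OS(=O)(=O)c1ccc(C)cc1)C(C)(OC)OC)CO
F6 | step 10 | (4S)-4-[(1E)-3,3-dimethoxybut-1-en-1-yl]-3-methyloxolan-2-one (both C3 epimers) | CC1C(=O)OC[C@H]1/C=C/C(C)(OC)OC
F7 | step 10 | (3S,4R)-3-chloro-4-[(1E)-3,3-dimethoxybut-1-en-1-yl]-3-methyloxolan-2-one | C[C@@]1(Cl)C(=O)OC[C@H]1/C=C/C(C)(OC)OC
F8 | step 10 | (3S,4R)-3-chloro-4-[(1E)-3,3-dimethoxybut-1-en-1-yl]-3-methyloxolan-2-ol (both anomers) | C[C@@]1(Cl)C(O)OC[C@H]1/C=C/C(C)(OC)OC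
F9 | step 10 | (2R,3S,4E)-5-bromo-3-chloro-2-[(1E)-3,3-dimethoxybut-1-en-1-yl]-3-methylpent-4-en-1-ol | C[C@@](Cl)(/C=C/Br)[C@H](/C=C/C(C)(OC)OC)CO
F10 | step 10 | (3E,5R,6S,7E)-8-bromo-6-chloro-5-(hydroxymethyl)-6-methylocta-3,7-dien-2-one | C[C@@](Cl)(/C=C/Br)[C@H](/C=C/C(C)=O)CO
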